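**Plan**

1. Numbering used below (carotenoid convention): ring C1 (CMe2) to C6, oxirane on C5 (CH3) and C6, then C7H2, C8 (C=O), C9 … C12' (CHO). The retrosynthesis cuts, in this order: C8=O back to C8–OH (oxidation last), C11=C12 (Horner–Wadsworth–Emmons with the symmetric dialdehyde 22), C8–C9 (Nozaki–Hiyama–Kishi), then C5–C6 together with C6–O.
2. Enabling feature: the oxirane bond C5–C6 is also a bond of the cyclohexane, C5 carries CH3 and C6 carries CH2–C8(=O). C5 is therefore the carbonyl carbon of a methyl ketone and C6 the beta carbon of an enal C6=C7–C8HO in the acyclic keto-enal 12.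
3. Forward: 12 is built linearly (C1/C6 from isobutyronitrile, C2–C4 from (S)-epichlorohydrin, C5/C18 from isopropenyl, C7/C8 from a cyanomethylphosphonate). In one flask a sulfide then adds to C6 with O-silylation, the sulfonium ylide at C6 closes the carbocycle onto C5=O, and the alkoxide closes the oxirane by expelling the sulfide.
4. Helpers and their removal: the sulfide leaves in the same flask; the enol silyl ether C7=C8–OSi (masked C7H2–C8HO) is cleaved in step 9; the C8 carbinol is oxidised in the last step, so the base-labile beta,gamma-epoxy ketone exists only in the final compound.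
5. Stereochemistry: C3 comes from (S)-epichlorohydrin. C5 and C6 come from the chair transition state of the ring closure (C3–OSi and C5–CH3 equatorial, alkoxide and sulfonium trans-diaxial), which places the oxirane anti to the C3 oxygen. The alkenes come from E-selective olefinations and a stereoretentive alkenyl iodide.

Key step: step 8

Remark: the C8 carbinol centre in 21, 23 and 24 and the enol ether geometry in 13–15 arise as mixtures; both are erased later (oxidation, hydrolysis), so they are left undefined.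

**Route**

Step 1
Reactants: 1 isobutyronitrile; 2 (S)-epichlorohydrin
Product: 4 2,2-dimethyl-3-[(2S)-oxiran-2-yl]propanenitrile, via chlorohydrin lithium alkoxide 3 (not isolated)
Conditions: LiN(i-Pr)2, THF, −78 °C; then 2, −78 °C to rt
Reagents that add atoms: none
Why: The lithiated nitrile, which has no further alpha-hydrogen, opens the oxirane of 2 at its CH2 terminus and alkoxide 3 then displaces chloride (alkylation of a nitrile anion with epichlorohydrin by epoxide opening and re-closure), so the stereocentre of 2 is never touched and becomes C3 of the target.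

Step 2
Reactants: 4 2,2-dimethyl-3-[(2S)-oxiran-2-yl]propanenitrile; 5 isopropenylmagnesium bromide
Product: 6 (4R)-4-hydroxy-2,2,6-trimethylhept-6-enenitrile
Conditions: CuI (10 mol %), THF, −40 to 0 °C; aq. NH4Cl
Reagents that add atoms: none
Why: Copper-catalysed Grignard opening of the terminal epoxide at CH2 (SN2) should be faster than addition to the hindered tertiary nitrile and installs C5 with its methyl group as a masked methyl ketone.

Step 3
Reactants: 6 (4R)-4-hydroxy-2,2,6-trimethylhept-6-enenitrile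
Product: 7 (4R)-4-{[tert-butyl(dimethyl)silyl]oxy}-2,2,6-trimethylhept-6-enenitrile
Conditions: t-BuMe2SiCl, imidazole, DMF, rt
Reagents that add atoms: tert-butyldimethylsilyl chloride, CC(C)(C)[Si](C)(C)Cl
Why: Standard silylation of the secondary alcohol, which also prevents lactol formation after the nitrile reduction.

Step 4
Reactants: 7 (4R)-4-{[tert-butyl(dimethyl)silyl]oxy}-2,2,6-trimethylhept-6-enenitrile
Product: 8 (4R)-4-{[tert-butyl(dimethyl)silyl]oxy}-2,2,6-trimethylhept-6-enal
Conditions: i-Bu2AlH, toluene, −78 °C; aq. potassium sodium tartrate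
Reagents that add atoms: water, O
Why: Partial reduction of the nitrile to the N-aluminio aldimine, which is not reduced further at low temperature and is hydrolysed on work-up (nitrile-to-aldehyde reduction).

Step 5
Reactants: 8 (4R)-4-{[tert-butyl(dimethyl)silyl]oxy}-2,2,6-trimethylhept-6-enal; 9 diethyl (cyanomethyl)phosphonate
Product: 10 (2E,6R)-6-{[tert-butyl(dimethyl)silyl]oxy}-4,4,8-trimethylnona-2,8-dienenitrile
Conditions: NaH, THF, 0 °C to rt
Reagents that add atoms: none
Why: Horner–Wadsworth–Emmons olefination of the alpha-quaternary aldehyde, in which the bulky tertiary substituent should enforce the E alkene.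

Step 6
Reactants: 10 (2E,6R)-6-{[tert-butyl(dimethyl)silyl]oxy}-4,4,8-trimethylnona-2,8-dienenitrile
Product: 11 (2E,6R)-6-{[tert-butyl(dimethyl)silyl]oxy}-4,4,8-trimethylnona-2,8-dienal
Conditions: i-Bu2AlH, CH2Cl2, −78 °C; aq. potassium sodium tartrate
Reagents that add atoms: water, O
Why: The same partial reduction applied to the conjugated nitrile should give the E enal (the classical two-carbon chain extension of polyene chemistry), the isolated alkene and the silyl ether being inert.

Step 7
Reactants: 11 (2E,6R)-6-{[tert-butyl(dimethyl)silyl]oxy}-4,4,8-trimethylnona-2,8-dienal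
Product: 12 (2E,6S)-6-{[tert-butyl(dimethyl)silyl]oxy}-4,4-dimethyl-8-oxonon-2-enal
Conditions: O3 (titrated to the alkene), CH2Cl2/MeOH, −78 °C; then Me2S
Reagents that add atoms: ozone, [O-][O+]=O
Why: Ozone attacks the electron-rich 1,1-disubstituted alkene much faster than the electron-poor enal C=C, so titrated ozonolysis with reductive work-up should unveil the methyl ketone selectively.

Step 8
Reactants: 12 (2E,6S)-6-{[tert-butyl(dimethyl)silyl]oxy}-4,4-dimethyl-8-oxonon-2-enal
Product: 15 tert-butyl({2-[(1S,4S,6R)-4-{[tert-butyl(dimethyl)silyl]oxy}-2,2,6-trimethyl-7-oxabicyclo[4.1.0]heptan-1-yl]ethenyl}oxy)dimethylsilane (E/Z mixture), via sulfonium triflate 13 (not isolated), via alkoxide sulfonium betaine 14 (not isolated)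
Conditions: tetrahydrothiophene (3 equiv), t-BuMe2SiOTf (1.05 equiv), CH2Cl2, −78 °C; then LiN(SiMe3)2 (1.1 equiv, THF), −78 to −10 °C
Reagents that add atoms: tert-butyldimethylsilyl trifluoromethanesulfonate, CC(C)(C)[Si](C)(C)OS(=O)(=O)C(F)(F)F; tetrahydrothiophene, C1CCSC1 (held only in 13 and 14)
Why: Proposed new method: the sulfide adds to the beta carbon (C6) of the silyl-triflate-activated enal to give the 3-silyloxyallyl sulfonium salt 13 (conjugate onium-silylation of enones and enals with sulfides or PPh3 and silyl triflates is known, as is deprotonation of the phosphonium analogues at this carbon); LiN(SiMe3)2 removes the only sulfonium alpha-hydrogen that is also allylic, the ylide carbon C6 adds to the C5 ketone, and the alkoxide of 14 displaces the sulfide at C6, so the closest known reaction types are the Corey–Chaykovsky epoxidation with allylic sulfonium ylides and the epoxy-annulation of carbonyl-tethered nucleophiles with vinyl sulfonium salts. The cyclohexane closes 6-exo-trig (C6 onto the exocyclic C5=O) and the oxirane 3-exo-tet (alkoxide onto C6 with loss of the sulfide). C5 is set in a chair transition state in which C5–CH3 stays equatorial to avoid the axial C1 methyl and the C3 silyloxy group stays equatorial, so the axial alkoxide is trans to the C3 oxygen; C6 is set because only the betaine with alkoxide and sulfonium trans-diaxial can close, the other betaines reverting, and the displacement inverts C6 and places C7 cis to the C3 oxygen. The step needs conjugate instead of carbonyl addition of the sulfide, ylide formation at C6 instead of on the thiolane ring (which would open a [2,3]-shift) or at the ketone, and attack through C6 and not C8; these are served by the reversibility of the sulfide addition, by the double activation of the C6–H and the absence of any beta-hydrogen for elimination (C1 quaternary, C7 vinylic), and by the six- versus eight-membered ring size. The silyl enol ether left at C7=C8 already carries the C7H2–C8 carbonyl oxidation level of the target.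

Step 9
Reactants: 15 tert-butyl({2-[(1S,4S,6R)-4-{[tert-butyl(dimethyl)silyl]oxy}-2,2,6-trimethyl-7-oxabicyclo[4.1.0]heptan-1-yl]ethenyl}oxy)dimethylsilane
Product: 16 2-[(1S,4S,6R)-4-{[tert-butyl(dimethyl)silyl]oxy}-2,2,6-trimethyl-7-oxabicyclo[4.1.0]heptan-1-yl]acetaldehyde
Conditions: Bu4NF (1.05 equiv), AcOH (2 equiv), THF, −78 °C; pH 7 buffer; used at once
Reagents that add atoms: none
Why: Fluoride cleaves the enol silyl ether far faster than the secondary alkyl silyl ether, and acetic acid protonates the enolate at C7 before it can open the oxirane (buffered desilylation of a silyl enol ether).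

Step 10
Reactants: 17 but-2-yn-1-ol
Product: 18 (2E)-3-iodobut-2-en-1-ol
Conditions: Cp2Zr(H)Cl (2.2 equiv), THF, rt; then I2, 0 °C
Reagents that add atoms: iodine, II
Why: Hydrozirconation of the 2-alkyn-1-ol as its zirconium alkoxide adds H and Zr syn with zirconium on the carbon remote from oxygen, and iodinolysis with retention should give the E iodoalkene.

Step 11
Reactants: 18 (2E)-3-iodobut-2-en-1-ol
Product: 19 (2E)-1-bromo-3-iodobut-2-ene
Conditions: CBr4, PPh3, CH2Cl2, 0 °C
Reagents that add atoms: carbon tetrabromide, BrC(Br)(Br)Br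
Why: Appel bromination of the primary allylic alcohol under neutral conditions, without allylic transposition or loss of alkene geometry.

Step 12
Reactants: 19 (2E)-1-bromo-3-iodobut-2-ene
Product: 20 diethyl [(2E)-3-iodobut-2-en-1-yl]phosphonate
Conditions: P(OEt)3, neat, 100 °C
Reagents that add atoms: triethyl phosphite, CCOP(OCC)OCC
Why: Michaelis–Arbuzov reaction at the allylic bromide; the alkenyl iodide does not react with the phosphite without a metal catalyst.

Step 13
Reactants: 16 2-[(1S,4S,6R)-4-{[tert-butyl(dimethyl)silyl]oxy}-2,2,6-trimethyl-7-oxabicyclo[4.1.0]heptan-1-yl]acetaldehyde; 20 diethyl [(2E)-3-iodobut-2-en-1-yl]phosphonate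
Product: 21 diethyl [(2E)-5-[(1S,4S,6R)-4-{[tert-butyl(dimethyl)silyl]oxy}-2,2,6-trimethyl-7-oxabicyclo[4.1.0]heptan-1-yl]-4-hydroxy-3-methylpent-2-en-1-yl]phosphonate (C4 epimers)
Conditions: CrCl2 (4 equiv), NiCl2 (2 mol %), DMSO, rt
Reagents that add atoms: none
Why: Nozaki–Hiyama–Kishi reaction: nickel-catalysed formation of the alkenylchromium species from the iodide with retention of geometry and its addition to the aldehyde under non-basic conditions that tolerate the phosphonate, the oxirane and the enolisable aldehyde; the new C8 carbinol centre is not controlled and is removed in step 16.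

Step 14
Reactants: 21 diethyl [(2E)-5-[(1S,4S,6R)-4-{[tert-butyl(dimethyl)silyl]oxy}-2,2,6-trimethyl-7-oxabicyclo[4.1.0]heptan-1-yl]-4-hydroxy-3-methylpent-2-en-1-yl]phosphonate; 22 (2E,4E,6E)-2,7-dimethylocta-2,4,6-trienedial
Product: 23 (2E,4E,6E,8E,10E)-13-[(1S,4S,6R)-4-{[tert-butyl(dimethyl)silyl]oxy}-2,2,6-trimethyl-7-oxabicyclo[4.1.0]heptan-1-yl]-12-hydroxy-2,7,11-trimethyltrideca-2,4,6,8,10-pentaenal (C12 epimers)
Conditions: NaN(SiMe3)2 (2.1 equiv), THF, −78 °C; then 22 (3 equiv), −78 to −20 °C
Reagents that add atoms: none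
Why: Horner–Wadsworth–Emmons olefination of the allylic phosphonate anion (formed beside the C8 alkoxide, which keeps the C8 oxygen from being eliminated) with an excess of the symmetric dialdehyde, which should give the E alkene at C11=C12 and leave the second formyl group free.

Step 15
Reactants: 23 (2E,4E,6E,8E,10E)-13-[(1S,4S,6R)-4-{[tert-butyl(dimethyl)silyl]oxy}-2,2,6-trimethyl-7-oxabicyclo[4.1.0]heptan-1-yl]-12-hydroxy-2,7,11-trimethyltrideca-2,4,6,8,10-pentaenal
Product: 24 (2E,4E,6E,8E,10E)-12-hydroxy-13-[(1S,4S,6R)-4-hydroxy-2,2,6-trimethyl-7-oxabicyclo[4.1.0]heptan-1-yl]-2,7,11-trimethyltrideca-2,4,6,8,10-pentaenal (C12 epimers)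
Conditions: Bu4NF (3 equiv), AcOH (3 equiv), THF, 0 °C to rt, dark
Reagents that add atoms: none
Why: Fluoride removes the secondary silyl ether; acetic acid buffers the medium so that the polyenal and the oxirane are not exposed to free alkoxide.

Step 16
Reactants: 24 (2E,4E,6E,8E,10E)-12-hydroxy-13-[(1S,4S,6R)-4-hydroxy-2,2,6-trimethyl-7-oxabicyclo[4.1.0]heptan-1-yl]-2,7,11-trimethyltrideca-2,4,6,8,10-pentaenal
Product: 25 (2E,4E,6E,8E,10E)-13-[(1S,4S,6R)-4-hydroxy-2,2,6-trimethyl-7-oxabicyclo[4.1.0]heptan-1-yl]-2,7,11-trimethyl-12-oxotrideca-2,4,6,8,10-pentaenal (CNP0310604.1)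
Conditions: MnO2 (activated, excess), CH2Cl2, rt, dark
Reagents that add atoms: none
Why: MnO2 should oxidise only the allylic C8 alcohol (conjugated with the pentaene), leaving the saturated C3 alcohol and the enal untouched, so that the base-labile beta,gamma-epoxy ketone is formed last under neutral conditions.

**Compound list**

1 | isobutyronitrile (2-methylpropanenitrile) | CC(C)C#N | starting material
2 | (S)-epichlorohydrin, (2S)-2-(chloromethyl)oxirane | ClC[C@@H]1CO1 | starting material
3 | lithium (2S)-1-chloro-4-cyano-4-methylpentan-2-olate | N#CC(C)(C)C[C@H]([O-])CCl.[Li+] | intermediate (not isolated)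
4 | 2,2-dimethyl-3-[(2S)-oxiran-2-yl]propanenitrile | N#CC(C)(C)C[C@H]1CO1 | intermediate
5 | isopropenylmagnesium bromide | CC(=C)[Mg]Br | starting material
6 | (4R)-4-hydroxy-2,2,6-trimethylhept-6-enenitrile | N#CC(C)(C)C[C@H](O)CC(C)=C | intermediate
7 | (4R)-4-{[tert-butyl(dimethyl)silyl]oxy}-2,2,6-trimethylhept-6-enenitrile | N#CC(C)(C)C[C@H](O[Si](C)(C)C(C)(C)C)CC(C)=C | intermediate
8 | (4R)-4-{[tert-butyl(dimethyl)silyl]oxy}-2,2,6-trimethylhept-6-enal | O=CC(C)(C)C[C@H](O[Si](C)(C)C(C)(C)C)CC(C)=C | intermediate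
9 | diethyl (cyanomethyl)phosphonate | CCOP(=O)(CC#N)OCC | starting material
10 | (2E,6R)-6-{[tert-butyl(dimethyl)silyl]oxy}-4,4,8-trimethylnona-2,8-dienenitrile | N#C/C=C/C(C)(C)C[C@H](O[Si](C)(C)C(C)(C)C)CC(C)=C | intermediate
11 | (2E,6R)-6-{[tert-butyl(dimethyl)silyl]oxy}-4,4,8-trimethylnona-2,8-dienal | O=C/C=C/C(C)(C)C[C@H](O[Si](C)(C)C(C)(C)C)CC(C)=C | intermediate
12 | (2E,6S)-6-{[tert-butyl(dimethyl)silyl]oxy}-4,4-dimethyl-8-oxonon-2-enal | O=C/C=C/C(C)(C)C[C@H](O[Si](C)(C)C(C)(C)C)CC(C)=O | intermediate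
13 | 1-[(6S)-1,6-bis{[tert-butyl(dimethyl)silyl]oxy}-4,4-dimethyl-8-oxonon-1-en-3-yl]thiolan-1-ium trifluoromethanesulfonate (C3 epimers, enol ether E/Z) | CC(=O)C[C@@H](O[Si](C)(C)C(C)(C)C)CC(C)(C)C(C=CO[Si](C)(C)C(C)(C)C)[S+]1CCCC1.[O-]S(=O)(=O)C(F)(F)F | intermediate (not isolated)
14 | (1R,2R,5S)-5-{[tert-butyl(dimethyl)silyl]oxy}-2-(2-{[tert-butyl(dimethyl)silyl]oxy}ethenyl)-1,3,3-trimethyl-2-(thiolan-1-ium-1-yl)cyclohexan-1-olate (betaine, alkoxide and sulfonium trans; lithium triflate alongside) | C[C@@]1([O-])C[C@@H](O[Si](C)(C)C(C)(C)C)CC(C)(C)[C@@]1(C=CO[Si](C)(C)C(C)(C)C)[S+]1CCCC1 | intermediate (not isolated)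
15 | tert-butyl({2-[(1S,4S,6R)-4-{[tert-butyl(dimethyl)silyl]oxy}-2,2,6-trimethyl-7-oxabicyclo[4.1.0]heptan-1-yl]ethenyl}oxy)dimethylsilane (E/Z mixture) | CC(C)(C)[Si](C)(C)OC=C[C@@]12O[C@]1(C)C[C@@H](O[Si](C)(C)C(C)(C)C)CC2(C)C | intermediate
16 | 2-[(1S,4S,6R)-4-{[tert-butyl(dimethyl)silyl]oxy}-2,2,6-trimethyl-7-oxabicyclo[4.1.0]heptan-1-yl]acetaldehyde | O=CC[C@@]12O[C@]1(C)C[C@@H](O[Si](C)(C)C(C)(C)C)CC2(C)C | intermediate
17 | but-2-yn-1-ol | CC#CCO | starting material
18 | (2E)-3-iodobut-2-en-1-ol | I/C(C)=C/CO | intermediate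
19 | (2E)-1-bromo-3-iodobut-2-ene | I/C(C)=C/CBr | intermediate
20 | diethyl [(2E)-3-iodobut-2-en-1-yl]phosphonate | CCOP(=O)(C/C=C(\C)I)OCC | intermediate
21 | diethyl [(2E)-5-[(1S,4S,6R)-4-{[tert-butyl(dimethyl)silyl]oxy}-2,2,6-trimethyl-7-oxabicyclo[4.1.0]heptan-1-yl]-4-hydroxy-3-methylpent-2-en-1-yl]phosphonate (C4 epimers) | CCOP(=O)(C/C=C(\C)C(O)C[C@@]12O[C@]1(C)C[C@@H](O[Si](C)(C)C(C)(C)C)CC2(C)C)OCC | intermediate
22 | (2E,4E,6E)-2,7-dimethylocta-2,4,6-trienedial | O=C/C(C)=C/C=C/C=C(\C)C=O | starting material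
23 | (2E,4E,6E,8E,10E)-13-[(1S,4S,6R)-4-{[tert-butyl(dimethyl)silyl]oxy}-2,2,6-trimethyl-7-oxabicyclo[4.1.0]heptan-1-yl]-12-hydroxy-2,7,11-trimethyltrideca-2,4,6,8,10-pentaenal (C12 epimers) | C\C(C=O)=C/C=C/C=C(C)/C=C/C=C(\C)C(O)C[C@@]12O[C@]1(C)C[C@@H](O[Si](C)(C)C(C)(C)C)CC2(C)C | intermediate
24 | (2E,4E,6E,8E,10E)-12-hydroxy-13-[(1S,4S,6R)-4-hydroxy-2,2,6-trimethyl-7-oxabicyclo[4.1.0]heptan-1-yl]-2,7,11-trimethyltrideca-2,4,6,8,10-pentaenal (C12 epimers) | C\C(C=O)=C/C=C/C=C(C)/C=C/C=C(\C)C(O)C[C@@]12O[C@]1(C)C[C@@H](O)CC2(C)C | intermediate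
25 | (2E,4E,6E,8E,10E)-13-[(1S,4S,6R)-4-hydroxy-2,2,6-trimethyl-7-oxabicyclo[4.1.0]heptan-1-yl]-2,7,11-trimethyl-12-oxotrideca-2,4,6,8,10-pentaenal (CNP0310604.1) | C\C(C=O)=C/C=C/C=C(C)/C=C/C=C(\C)C(=O)C[C@@]12O[C@]1(C)C[C@@H](O)CC2(C)C | target

**Count and risks**

Total steps: 16. Longest linear sequence: 13 (steps 1–9 and 13–16); steps 10–12 make the side fragment 20.

Steps most likely to fail:

Step 8 (Proposed new method). What may go wrong: the sulfide may add to the carbonyl carbon instead of the hindered beta carbon; deprotonation may occur on the thiolane ring and be followed by a [2,3]-shift; or bond formation between two fully substituted carbons may be too slow, so that the ylide decays.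

Step 9. What may go wrong: elimination opening of the oxirane through the aldehyde enolate that fluoride sets free, or allylic opening of the vinyl oxirane by adventitious acid. Fallback that never forms that enolate, setting out from 15 and coming back at 16: ozonolysis of the enol ether (O3, CH2Cl2, pyridine, −78 °C; Me2S) should give the epoxy aldehyde F2. Wittig methylenation (Ph3P=CH2 from Ph3PCH3Br and KN(SiMe3)2, THF, 0 °C) gives the vinyl oxirane F3. Hydroboration with 9-BBN and oxidation with NaBO3 give the alcohol F1. Buffered Dess–Martin oxidation then gives 16, which is used at once in step 13.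

Step 14. What may go wrong: loss of alkene geometry (rotation about C9–C10 in the allyl anion, E/Z mixture at C11=C12), double olefination of the dialdehyde, or attack of the C8 alkoxide on the oxirane. Fallback that olefinates before the sensitive ring is attached, setting out from 20, 22 and 16 and coming back at 25: 20 (NaN(SiMe3)2, THF, −78 °C) and excess 22 should give the iodo pentaenal F4, which can be purified to the all-E isomer. NaBH4 (MeOH, 0 °C) reduces it to the iodo pentaenol F5. A Nozaki–Hiyama–Kishi reaction of F5 with 16 (CrCl2, NiCl2 cat., DMSO) gives the diol F6. Bu4NF/AcOH removes the silyl group to give the triol F7. MnO2 then oxidises both allylic alcohols (C8 and C12') in one operation to 25.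

Further compounds
F1 | step 9 | 2-[(1S,4S,6R)-4-{[tert-butyl(dimethyl)silyl]oxy}-2,2,6-trimethyl-7-oxabicyclo[4.1.0]heptan-1-yl]ethan-1-ol | OCC[C@@]12O[C@]1(C)C[C@@H](O[Si](C)(C)C(C)(C)C)CC2(C)C
F2 | step 9 | (1S,4S,6R)-4-{[tert-butyl(dimethyl)silyl]oxy}-2,2,6-trimethyl-7-oxabicyclo[4.1.0]heptane-1-carbaldehyde | O=C[C@@]12O[C@]1(C)C[C@@H](O[Si](C)(C)C(C)(C)C)CC2(C)C
F3 | step 9 | tert-butyl{[(1R,3S,6S)-6-ethenyl-1,5,5-trimethyl-7-oxabicyclo[4.1.0]heptan-3-yl]oxy}dimethylsilane | C=C[C@@]12O[C@]1(C)C[C@@H](O[Si](C)(C)C(C)(C)C)CC2(C)C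
F4 | step 14 | (2E,4E,6E,8E,10E)-11-iodo-2,7-dimethyldodeca-2,4,6,8,10-pentaenal | C\C(C=O)=C/C=C/C=C(C)/C=C/C=C(\C)I
F5 | step 14 | (2E,4E,6E,8E,10E)-11-iodo-2,7-dimethyldodeca-2,4,6,8,10-pentaen-1-ol | C\C(CO)=C/C=C/C=C(C)/C=C/C=C(\C)I
F6 | step 14 | (2E,4E,6E,8E,10E)-13-[(1S,4S,6R)-4-{[tert-butyl(dimethyl)silyl]oxy}-2,2,6-trimethyl-7-oxabicyclo[4.1.0]heptan-1-yl]-2,7,11-trimethyltrideca-2,4,6,8,10-pentaene-1,12-diol (C12 epimers) | C\C(CO)=C/C=C/C=C(C)/C=C/C=C(\C)C(O)C[C@@]12O[C@]1(C)C[C@@H](O[Si](C)(C)C(C)(C)C)CC2(C)C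
F7 | step 14 | (2E,4E,6E,8E,10E)-13-[(1S,4S,6R)-4-hydroxy-2,2,6-trimethyl-7-oxabicyclo[4.1.0]heptan-1-yl]-2,7,11-trimethyltrideca-2,4,6,8,10-pentaene-1,12-diol (C12 epimers) | C\C(CO)=C/C=C/C=C(C)/C=C/C=C(\C)C(O)C[C@@]12O[C@]1(C)C[C@@H](O)CC2(C)C
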